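**Retrosynthetic overview**
1. Target 17 ← N-Cbz 6-alkynyl dihydropyridinone 15: one hydrogenation saturates the chain and frees the amine; the C3 ketone is reduced last on the N–H chair.
2. 15 ← C6–C1' bond: BF3-mediated alkynylation of hemiaminal 4 with the unprotected triyne diol 12 (new step; sets C6 cis to the 2-methyl group).
3. 4 ← oxidative furan → dihydropyridinone ring expansion (aza-Achmatowicz) of the Cbz carbamate of (R)-1-(furan-2-yl)ethanamine; this forms the only ring of the target.
4. 12 ← octa-1,7-diyne as linchpin: (S)-propylene oxide at one end, (S)-epichlorohydrin then acetylide at the other; both carbinol centres come from the epoxides.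

Assumption: (1R)-1-(furan-2-yl)ethan-1-amine is bought as the single enantiomer; the hemiaminal carbon C6 of 4 (and of F3) is left unspecified because it is erased on ionisation.

**Route**

Step 1
Reactants: 1 (1R)-1-(furan-2-yl)ethan-1-amine
Product: 2 benzyl N-[(1R)-1-(furan-2-yl)ethyl]carbamate
Conditions: CbzCl, aq NaOH, THF, 0 °C
Reagents that add atoms: benzyl chloroformate, O=C(Cl)OCc1ccccc1
Why: Schotten–Baumann N-acylation gives the carbamate N–H needed as the internal nucleophile of the ring expansion, without touching the stereocentre.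

Step 2
Reactants: 2 benzyl N-[(1R)-1-(furan-2-yl)ethyl]carbamate
Product: 4 benzyl (2R)-6-hydroxy-2-methyl-3-oxo-3,6-dihydro-2H-pyridine-1-carboxylate, via keto-enal 3 (not isolated)
Conditions: mCPBA, CH2Cl2, 0 °C → rt
Reagents that add atoms: mCPBA (3-chloroperoxybenzoic acid), OOC(=O)c1cccc(Cl)c1
Why: Aza-Achmatowicz oxidative ring expansion, in which the peracid opens the furan to the Z-keto-enal 3 and the carbamate N–H closes on the aldehyde to the six-membered hemiaminal; C2 is untouched and C6 is an anomeric mixture of no consequence.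

Step 3
Reactants: 5 octa-1,7-diyne; 6 (2S)-2-methyloxirane
Product: 7 (2S)-undeca-4,10-diyn-2-ol
Conditions: 5 (3 equiv), n-BuLi (1 equiv), THF, −78 °C; BF3·OEt2; then 6, −78 °C
Reagents that add atoms: none
Why: Yamaguchi–Hirao BF3-mediated opening of the epoxide by the mono-lithium acetylide at the CH2 terminus carries the (S) centre over unchanged, and the excess diyne (recovered) limits reaction to one end.

Step 4
Reactants: 7 (2S)-undeca-4,10-diyn-2-ol; 8 (2S)-2-(chloromethyl)oxirane
Product: 9 (2S,13S)-1-chlorotetradeca-4,10-diyne-2,13-diol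
Conditions: n-BuLi (2.1 equiv), THF, −78 °C; BF3·OEt2 (2.5 equiv); then 8, −78 °C
Reagents that add atoms: none
Why: Yamaguchi–Hirao opening with the alkoxide/acetylide dianion (alkoxide masked as its BF3 ate complex) occurs at the epoxide CH2 and not at C–Cl at −78 °C, so the epichlorohydrin centre is retained as (S).

Step 5
Reactants: 9 (2S,13S)-1-chlorotetradeca-4,10-diyne-2,13-diol; 10 lithium acetylide–ethane-1,2-diamine complex
Product: 12 (2S,13R)-hexadeca-4,10,15-triyne-2,13-diol, via epoxide 11 (not isolated)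
Conditions: 10 (5 equiv), DMSO–THF, 0 °C → rt
Reagents that add atoms: none
Why: Base closes the chlorohydrin to terminal epoxide 11 (Williamson) and acetylide opens it at the CH2 terminus (SN2) without breaking a bond to the stereocentre; the descriptor changes from S to R only through CIP priorities.

Step 6
Reactants: 4 benzyl (2R)-6-hydroxy-2-methyl-3-oxo-3,6-dihydro-2H-pyridine-1-carboxylate; 12 (2S,13R)-hexadeca-4,10,15-triyne-2,13-diol
Product: 15 benzyl (2R,6R)-6-[(4S,15S)-4,15-dihydroxyhexadeca-1,6,12-triyn-1-yl]-2-methyl-3-oxo-3,6-dihydro-2H-pyridine-1-carboxylate, via lithium alkynyltrifluoroborate 13 (not isolated), via N-acyliminium ion 14 (not isolated)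
Conditions: 12 (1 equiv), n-BuLi (3 equiv), THF, −78 °C; BF3·OEt2 (6 equiv); then 4 (1.5 equiv) in CH2Cl2, −78 → −30 °C; aq NaHCO3
Reagents that add atoms: none
Why: Proposed new method: a BF3-mediated Kishi-type C-alkynylation of an aza-Achmatowicz hemiaminal that still carries its enone, using the lithium alkynyltrifluoroborate 13 made in the flask from unprotected 12 (both alkoxides masked as O–BF3Li groups, so no protecting groups are needed). Excess BF3 ionises C6–OH of 4 to the N-acyliminium ion 14, whose 2-methyl group sits pseudoaxial to avoid allylic 1,3-strain with the Cbz group; the slim alkynyl group is transferred ipso from boron along the axial trajectory on the same face (the trans product would force one substituent into the carbamate plane), giving the 2,6-cis (2R,6R) product. The base-free medium at −78 °C should outrun loss of the C2 proton (aromatisation to a 3-hydroxypyridinium), and the s-trans enone cannot undergo boron-mediated conjugate alkynylation. The closest known reactions are BF3-promoted additions of potassium alkynyltrifluoroborates to simple cyclic N-acyliminium ions and allylsilane additions to aza-Achmatowicz-derived N-sulfonyliminium ions after ketone reduction; to my knowledge neither has been shown on the enone-bearing hemiaminal or with a free alkynediol.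

Step 7
Reactants: 15 benzyl (2R,6R)-6-[(4S,15S)-4,15-dihydroxyhexadeca-1,6,12-triyn-1-yl]-2-methyl-3-oxo-3,6-dihydro-2H-pyridine-1-carboxylate
Product: 17 (2R,3S,6S)-6-[(4S,15S)-4,15-dihydroxyhexadecyl]-2-methylpiperidin-3-ol, via amino ketone 16 (not isolated)
Conditions: H2 (1 atm), Pd/C, EtOH, rt; filter; NaBH4, EtOH, −40 °C
Reagents that add atoms: none
Why: Heterogeneous hydrogenation saturates three alkynes and the enone C=C and hydrogenolyses Cbz without touching a stereocentre (C2, now epimerisable, stays in the favoured 2,6-cis diequatorial form), and substrate-controlled NaBH4 reduction by axial attack on that chair (only one syn-axial C–H, at C5) gives the equatorial 3-OH trans to the 2-methyl group, i.e. (3S).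

**Compound list**
1 | (1R)-1-(furan-2-yl)ethan-1-amine | C[C@@H](N)c1ccco1 | starting material
2 | benzyl N-[(1R)-1-(furan-2-yl)ethyl]carbamate | C[C@@H](NC(=O)OCc1ccccc1)c1ccco1 | intermediate
3 | benzyl N-[(2R,4Z)-3,6-dioxohex-4-en-2-yl]carbamate | O=C/C=C\C(=O)[C@@H](C)NC(=O)OCc1ccccc1 | intermediate
4 | benzyl (2R)-6-hydroxy-2-methyl-3-oxo-3,6-dihydro-2H-pyridine-1-carboxylate (C6 anomers) | C[C@H]1N(C(=O)OCc2ccccc2)C(O)C=CC1=O | intermediate
5 | octa-1,7-diyne | C#CCCCCC#C | starting material
6 | (2S)-2-methyloxirane | C[C@H]1CO1 | starting material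
7 | (2S)-undeca-4,10-diyn-2-ol | C[C@H](O)CC#CCCCCC#C | intermediate
8 | (2S)-2-(chloromethyl)oxirane | ClC[C@@H]1CO1 | starting material
9 | (2S,13S)-1-chlorotetradeca-4,10-diyne-2,13-diol | C[C@H](O)CC#CCCCCC#CC[C@H](O)CCl | intermediate
10 | lithium acetylide–ethane-1,2-diamine complex | [Li+].[C-]#C.NCCN | starting material
11 | (2S)-12-[(2S)-oxiran-2-yl]dodeca-4,10-diyn-2-ol | C[C@H](O)CC#CCCCCC#CC[C@H]1CO1 | intermediate
12 | (2S,13R)-hexadeca-4,10,15-triyne-2,13-diol | C[C@H](O)CC#CCCCCC#CC[C@H](O)CC#C | intermediate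
13 | trilithium tris(trifluoroborate) of 12 (C-alkynyl–BF3 at C16, O–BF3 at both carbinol oxygens; configuration as in 12) | [Li+].[Li+].[Li+].C[C@H](O[B-](F)(F)F)CC#CCCCCC#CC[C@H](O[B-](F)(F)F)CC#C[B-](F)(F)F | intermediate
14 | (2R)-1-[(benzyloxy)carbonyl]-2-methyl-3-oxo-2,3-dihydropyridin-1-ium hydroxytrifluoroborate | C[C@@H]1C(=O)C=CC=[N+]1C(=O)OCc1ccccc1.O[B-](F)(F)F | intermediate
15 | benzyl (2R,6R)-6-[(4S,15S)-4,15-dihydroxyhexadeca-1,6,12-triyn-1-yl]-2-methyl-3-oxo-3,6-dihydro-2H-pyridine-1-carboxylate | C[C@H](O)CC#CCCCCC#CC[C@H](O)CC#C[C@H]1C=CC(=O)[C@@H](C)N1C(=O)OCc1ccccc1 | intermediate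
16 | (2R,6S)-6-[(4S,15S)-4,15-dihydroxyhexadecyl]-2-methylpiperidin-3-one | C[C@H](O)CCCCCCCCCC[C@H](O)CCC[C@H]1CCC(=O)[C@@H](C)N1 | intermediate
17 | (2R,3S,6S)-6-[(4S,15S)-4,15-dihydroxyhexadecyl]-2-methylpiperidin-3-ol | C[C@H](O)CCCCCCCCCC[C@H](O)CCC[C@H]1CC[C@H](O)[C@@H](C)N1 | target

**Count and risks**
Total steps: 7. Longest linear sequence: 5 (steps 3, 4, 5, 6, 7, from octa-1,7-diyne).

Step 6 (the proposed new alkynylation). Risks are aromatisation of cation 14 by loss of the C2 proton, which would also erase C2, and incomplete cis selectivity. The fallback uses known reaction types, sets out from 2 and 12 and comes back at 16. Carbamate 2 is brominated at furan C5 (NBS, DMF, −20 °C) to benzyl N-[(1R)-1-(5-bromofuran-2-yl)ethyl]carbamate F1. Sonogashira coupling with 12 (PdCl2(PPh3)2, CuI, Et3N, THF) gives benzyl N-[(1R)-1-{5-[(4S,15S)-4,15-dihydroxyhexadeca-1,6,12-triyn-1-yl]furan-2-yl}ethyl]carbamate F2. The same mCPBA ring expansion then gives benzyl (2R)-6-[(4S,15S)-4,15-dihydroxyhexadeca-1,6,12-triyn-1-yl]-6-hydroxy-2-methyl-3-oxo-3,6-dihydro-2H-pyridine-1-carboxylate F3. Hydrogenation over Pd/C saturates the chain and removes Cbz; the free amine condenses with the C6 ketone, and the cyclic imine is hydrogenated to the 2,6-cis amino ketone 16, which is reduced with NaBH4 as in step 7. Here C6 is set by imine hydrogenation instead of iminium alkynylation.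

Step 4 (epichlorohydrin opening by a dianion carrying a free alkoxide in the presence of BF3). The fallback inverts the order of linchpin assembly with the alcohol protected; it sets out from 7 and comes back at 12. Commercial (2R)-2-(chloromethyl)oxirane is opened by lithium (trimethylsilyl)acetylide/BF3·OEt2 to (2R)-1-chloro-5-(trimethylsilyl)pent-4-yn-2-ol F4, which NaH in THF closes to trimethyl{3-[(2R)-oxiran-2-yl]prop-1-yn-1-yl}silane F5. Alcohol 7 is silylated (TBSCl, imidazole) to tert-butyl(dimethyl){[(2S)-undeca-4,10-diyn-2-yl]oxy}silane F6. Its lithium acetylide opens F5 under BF3·OEt2 to (4S,15S)-15-{[tert-butyl(dimethyl)silyl]oxy}-1-(trimethylsilyl)hexadeca-1,6,12-triyn-4-ol F7, and TBAF removes both silyl groups to give 12.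

Step 7 (C3 selectivity of the hydride reduction; a 3-epimer would be hard to separate). The fallback replaces substrate control by catalyst control: amino ketone 16 is reduced with an (S)-selective ketoreductase of the kind used for piperidin-3-ones (KRED, NADP+, i-PrOH, pH 7 buffer with DMSO co-solvent, 30 °C) to give 17 directly. It sets out from 16 and comes back at 17; no new compound is made on this path, F0.

**Further compounds**
F1 | step 6 | benzyl N-[(1R)-1-(5-bromofuran-2-yl)ethyl]carbamate | C[C@@H](NC(=O)OCc1ccccc1)c1ccc(Br)o1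
F2 | step 6 | benzyl N-[(1R)-1-{5-[(4S,15S)-4,15-dihydroxyhexadeca-1,6,12-triyn-1-yl]furan-2-yl}ethyl]carbamate | C[C@H](O)CC#CCCCCC#CC[C@H](O)CC#Cc1ccc(o1)[C@@H](C)NC(=O)OCc1ccccc1
F3 | step 6 | benzyl (2R)-6-[(4S,15S)-4,15-dihydroxyhexadeca-1,6,12-triyn-1-yl]-6-hydroxy-2-methyl-3-oxo-3,6-dihydro-2H-pyridine-1-carboxylate | C[C@H](O)CC#CCCCCC#CC[C@H](O)CC#CC1(O)C=CC(=O)[C@@H](C)N1C(=O)OCc1ccccc1
F4 | step 4 | (2R)-1-chloro-5-(trimethylsilyl)pent-4-yn-2-ol | ClC[C@H](O)CC#C[Si](C)(C)C
F5 | step 4 | trimethyl{3-[(2R)-oxiran-2-yl]prop-1-yn-1-yl}silane | C[Si](C)(C)C#CC[C@@H]1CO1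
F6 | step 4 | tert-butyl(dimethyl){[(2S)-undeca-4,10-diyn-2-yl]oxy}silane | C[C@H](O[Si](C)(C)C(C)(C)C)CC#CCCCCC#C
F7 | step 4 | (4S,15S)-15-{[tert-butyl(dimethyl)silyl]oxy}-1-(trimethylsilyl)hexadeca-1,6,12-triyn-4-ol | C[C@H](O[Si](C)(C)C(C)(C)C)CC#CCCCCC#CC[C@H](O)CC#C[Si](C)(C)C
F0 | step 7 | none | none
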